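Abbreviations: TBS = tert-butyldimethylsilyl, TBDPS = tert-butyldiphenylsilyl, TBSO and TBDPSO the corresponding silyloxy groups. Flavanone numbering is used (O1, C2, C3, C4, C4a, C5–C8, C8a; ring B primed; side chain C1″–C4″).

## The problem

Licoleafol (15) is a (2S)-flavanone. Its dihydropyranone ring C is fused to the phloroglucinol-type ring A at C4a–C8a, carries the catechol ring B on C2 and the ketone on C4, and ring A bears an (E)-4-hydroxy-3-methylbut-2-enyl chain on C8. The only stereocentre, C2, is benzylic, bound to the aryl ether oxygen O1 and β to the ketone, so it is lost by retro-oxa-Michael opening as soon as a phenoxide or a strong acid meets the finished flavanone. No permanent second centre can steer C2, but a temporary centre at C4 can be set together with it and erased afterwards. The chain must sit on C8 and not on C6, and these positions differ only in which of the two ring-A oxygens ortho to C4a becomes O1. The trisubstituted E-alkene with its allylic primary alcohol lies between O1 and the C7 oxygen; it cyclises or ionises under strong acid and rules out hydrogenation and Lewis-acid dealkylation. The catechol and the 5,7-diphenol are easily oxidised, so all five hydroxyls need groups that fall under nearly neutral conditions. The enabling feature is that the O1–C2 and C3–C4 bonds of ring C enclose the C2–C3 unit with its aryl group, which is a styrene, while the remainder, O1–C8a–C4a–C4, is an ortho-quinone methide. The oxygens on C5, C7 and C8a stabilise the cationic character at C4 of that methide, and an alkoxy group on the methide carbon delivers C4 one oxidation step away from the ketone.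

## Retrosynthesis

**15 from 14.** No skeletal bond is cut; five O–Si bonds are removed from the pentasilyl flavanone 14. Silyl ethers are preferred to methyl, benzyl or methoxymethyl ethers because buffered fluoride spares the alkene, the allylic alcohol and C2. The four phenols carry TBS groups. The single alkyl oxygen carries TBDPS, because it has to outlast a strong Brønsted acid and methanol in the key step, where a primary TBS ether would be the first group to fall.

**14 from 12.** The C4 carbonyl is traced to a C4 methyl ether, so the (2S,4S)-4-methoxyflavan 12 becomes the target of the ring-forming step; water adds at C4 and hemiketal 13 collapses to the ketone. A C4-unsubstituted flavan would need a harder double benzylic oxidation, and a flavan-4-ol would cost an extra step. In 12 the C4–H bond is α to oxygen, benzylic to the most electron-rich ring and pseudo-axial in the cis isomer, which is what a hydride-abstracting oxidant prefers. The forward step must take that hydrogen and leave C2–H and the C1″ methylene alone.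

**12 from 6 and 9.** Cutting O1–C2 and C3–C4 divides 12 into salicylaldehyde 6 and styrene 9, two fragments of similar size joined by trimethyl orthoformate through acetal 10 and methide 11. The neighbouring cuts are weaker. O1–C2 alone leads to a chalcone whose oxa-Michael closure is reversible and racemisation-prone. C4–C4a is an acylation that leaves the stereocentre unsolved. C2–C3 needs an already cyclic acetal. The chosen cut forms the ring, both stereocentres and the C4 oxygen in one operation. It asks for the styrene CH2 to bond to C4, for 2,4-cis closure, and for facial control by a chiral counter-anion.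

**6 from 5, and 5 from 3 and 4.** Two O–Si bonds are removed from 6 to give triol 5. The C–C bond between the ring and C1″ is then cut to give 2,4,6-trihydroxybenzaldehyde 4 and allylic chloride 3. The two nucleophilic ring carbons of 4 are equivalent, so mono-C-alkylation can give only one constitution. A Claisen route would scramble the alkene geometry and a cross-coupling would need a halogenated, differentially protected arene. The forward steps must hold at mono-alkylation and then silylate the 4- and 6-hydroxyls while the chelated, doubly flanked 2-hydroxyl stays free. That free hydroxyl becomes O1 and so fixes the chain on C8.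

**3 from 2, and 2 from 1.** The O–Si bond and then the C–Cl bond are removed, leading to racemic 2-methyl-2-vinyloxirane 1. Its 1,4-opening by chloride sets the E-alkene and both termini of the chain in one step.

**9 from 8, and 8 from 7.** The vinyl C=C bond is cut by Wittig methylenation to aldehyde 8, which is the bis-silyl ether of 3,4-dihydroxybenzaldehyde 7.

## Roads not taken

Alternative 1: Ring A is cut at C8a–C8 and C6–C7 (Danheiser benzannulation). Heating 3-ethoxycyclobut-2-en-1-one A1 with siloxyalkyne A2 would give a vinylketene, which adds the alkyne in a [2+2] step, opens and closes by 6π electrocyclisation to phenol A3. A3 has the chain flanked by the free hydroxyl (future O1) and the triisopropylsilyl ether (future O7), with the C5 oxygen as an ethyl ether.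
- Merit: the position of the chain between two differentiated oxygens is fixed by construction. This is better than the chosen plan, which relies on steric discrimination between two hydroxyls in step 4.
- Weak points: ring C and C2 are untouched. C4a acylation, ring closure and an asymmetric step would still follow, so the benzannulation is a long preamble. A2 is a multistep skipped enyne that must survive thermolysis. The C5 ethyl ether can only be removed with boron halides, in the presence of the allylic alcohol, the alkene and an epimerisable C2.
- Comparison: the chosen plan answers the regiochemical advantage with a fallback in which the formyl group is introduced ortho to the single free hydroxyl. It builds ring C and the stereocentre in the same step that joins the fragments.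

Alternative 2: The C2–C3 bond is cut (Petasis–Ferrier shift). A chiral Brønsted acid would ionise the acetal C–O bond of racemic benzodioxine A4, and the freed enol carbon would attack the aryloxy oxocarbenium carbon to give pentakis-O-TBS licoleafol A5.
- Merits: the product is already at the ketone oxidation level, which saves step 8 of the chosen plan. The process is enantioconvergent because the acetal centre is erased on ionisation. In both respects it is better than the chosen plan.
- Weak points: A4 needs methylenation with Cp2TiMe2 of a hindered ester-type carbonyl next to a silyloxy group, and it is an enol ether acetal that hydrolyses on handling. It needs the same ring-A differentiation as 6. The long-lived ion pair can dissociate or collapse to the open enone, and the flavanone product equilibrates with that open form under acid. No closely related asymmetric version exists. The primary TBS ether of A5 is exposed to the acid.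
- Comparison: the chosen plan has a known achiral version of its key step and known chiral-acid methide cycloadditions on either side of it. It also offers a diastereomer (12) at which stereochemical purity can be upgraded before the ketone exists.

Alternative 3: O1–C8a and C4–C4a are cut (aryne annulation). CsF would generate the C4a–C8a aryne from silyl triflate A6, the hydroxyl of (S)-hydroxy ester A7 would add at C8a, and the aryl anion at C4a would acylate on the ester to give A8.
- Merits: C2 comes from A7, available by established asymmetric carbonyl reduction (RuCl2(BINAP)-catalysed hydrogenation). This is more secure than a new asymmetric method and is better than the chosen plan on that point. The ketone is formed directly, and the C5 alkoxy group directs the oxygen nucleophile to C8a.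
- Weak points: A6 is a pentasubstituted arene that needs a long linear synthesis and again the placement of the chain. Alcohols are poor aryne nucleophiles, and proton transfer to the aryl anion competes with acylation. Basic fluoride can dehydrate A7 and open ring C of A8 with loss of C2. The four methoxymethyl ethers need acid at the end, next to the allylic alcohol.
- Comparison: the chosen plan offers far fewer steps, simple precursors, and a racemic-plus-resolution fallback that also ends in a single enantiomer.

Key step: step 7

Assumption: the antipode of the chiral acid that gives the 2S,4S product cannot be derived from structure alone. The enantiomer that delivers this product is meant, and the first analysis of 12 checks the sense.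

## Route

Step 1
Reactants: 1 2-methyl-2-vinyloxirane (racemic)
Product: 2 (E)-4-chloro-2-methylbut-2-en-1-ol
Conditions: TiCl4, CH2Cl2, −85 °C; aqueous HCl work-up
Reagents that add atoms: titanium tetrachloride, Cl[Ti](Cl)(Cl)Cl
Why: Lewis-acid activation of the vinyl epoxide and delivery of chloride to the vinyl terminus (SN2′, 1,4-opening), a known transformation of this epoxide. The E-alkene, with CH2OH and CH2Cl trans, is expected from the s-trans conformer.

Step 2
Reactants: 2 (E)-4-chloro-2-methylbut-2-en-1-ol
Product: 3 tert-butyl{[(E)-4-chloro-2-methylbut-2-en-1-yl]oxy}diphenylsilane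
Conditions: TBDPSCl, imidazole, CH2Cl2, 0 °C
Reagents that add atoms: tert-butyldiphenylsilyl chloride, CC(C)(C)[Si](Cl)(c1ccccc1)c1ccccc1
Why: Standard silylation of a primary alcohol. The allylic chloride is not displaced by imidazole at 0 °C on this time scale.

Step 3
Reactants: 3 tert-butyl{[(E)-4-chloro-2-methylbut-2-en-1-yl]oxy}diphenylsilane; 4 2,4,6-trihydroxybenzaldehyde (excess)
Product: 5 3-[(E)-4-(TBDPSO)-3-methylbut-2-enyl]-2,4,6-trihydroxybenzaldehyde
Conditions: DBU, NaI (cat.), THF, 0 °C to rt
Reagents that add atoms: none
Why: C-alkylation of the ambident phloroglucinaldehyde anion by an allylic halide at its primary carbon (SN2, the usual C-prenylation of acylphloroglucinols), with the allylic iodide formed in situ. The two ring carbons are equivalent, excess 4 suppresses double alkylation, and the E geometry is not touched.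

Step 4
Reactants: 5 3-[(E)-4-(TBDPSO)-3-methylbut-2-enyl]-2,4,6-trihydroxybenzaldehyde
Product: 6 4,6-bis(TBSO)-3-[(E)-4-(TBDPSO)-3-methylbut-2-enyl]-2-hydroxybenzaldehyde
Conditions: TBSCl (2.1 equiv), imidazole, CH2Cl2, 0 °C
Reagents that add atoms: tert-butyldimethylsilyl chloride, CC(C)(C)[Si](C)(C)Cl
Why: Site-selective silylation. The unchelated 4-hydroxyl and the 6-hydroxyl (one ortho neighbour) should react, while the 2-hydroxyl, flanked by the formyl group and the chain and held in the hydrogen bond to the carbonyl, should stay free. The position of the free hydroxyl is to be confirmed by two-dimensional NMR before use.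

Step 5
Reactants: 7 3,4-dihydroxybenzaldehyde
Product: 8 3,4-bis(TBSO)benzaldehyde
Conditions: TBSCl (2.4 equiv), imidazole, DMF, rt
Reagents that add atoms: tert-butyldimethylsilyl chloride, CC(C)(C)[Si](C)(C)Cl
Why: Routine bis-silylation of a catechol.

Step 6
Reactants: 8 3,4-bis(TBSO)benzaldehyde
Product: 9 3,4-bis(TBSO)styrene
Conditions: Ph3PCH3Br, KOtBu (slight deficit), THF, 0 °C
Reagents that add atoms: methyltriphenylphosphonium bromide, C[P+](c1ccccc1)(c1ccccc1)c1ccccc1.[Br-]
Why: Wittig methylenation of an aryl aldehyde with the non-stabilised ylide. Aryl silyl ethers tolerate the ylide when no excess alkoxide is present.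

Step 7
Reactants: 6 4,6-bis(TBSO)-3-[(E)-4-(TBDPSO)-3-methylbut-2-enyl]-2-hydroxybenzaldehyde; 9 3,4-bis(TBSO)styrene
Product: 12 (2S,4S)-5,7-bis(TBSO)-2-[3,4-bis(TBSO)phenyl]-8-[(E)-4-(TBDPSO)-3-methylbut-2-enyl]-4-methoxychromane (2,4-cis), via dimethyl acetal 10 (not isolated), via 4-methoxy ortho-quinone methide 11 (not isolated)
Conditions: HC(OMe)3, 3,3′-bis(2,4,6-triisopropylphenyl)-1,1′-binaphthyl-2,2′-diyl N-triflylphosphoramide (5 mol %, antipode chosen for the 2S,4S configuration), 5 Å molecular sieves, toluene, rt then −40 °C; 9 added slowly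
Reagents that add atoms: trimethyl orthoformate, COC(OC)OC
Why: Proposed new method: acid-catalysed exchange with the orthoformate gives acetal 10, which loses methanol to methide 11 (when protonated, an oxocarbenium ion whose phenol is hydrogen-bonded to the chiral phosphoramide anion); the terminal carbon of 9 bonds to the methide carbon (C3–C4) and O1 then captures the benzylic cation (O1–C2), an asynchronous inverse-demand hetero-Diels–Alder reaction. The closest known reaction types are the achiral acid-catalysed coupling of salicylaldehydes, trimethyl orthoformate and styrenes to 2,4-cis-4-methoxyflavans and the chiral N-triflylphosphoramide-catalysed [4+2] cycloaddition of ortho-quinone methides from ortho-hydroxybenzyl alcohols with styrenes; the enantioselective use of an alkoxy methide made from an aldehyde is the untested part. Ring C closes in a [4+2] mode, in the stepwise limit a 6-endo capture of the C2 cation by the phenolic oxygen. C4 is set by the face of the ion-paired methide that the catalyst leaves open, and C2 follows from C4 through the endo transition state of the E-methide or, in the stepwise limit, through chair-like closure with aryl and methoxy both pseudo-equatorial, so the 2,4-cis isomer is expected. Regiochemistry needs the styrene CH2 to meet C4, which the polarity of both partners secures (three oxygen donors on the methide, a para-silyloxy group on the styrene). Chemoselectivity for the styrene over the side-chain alkene rests on the inductively deactivating allylic silyloxy group of that alkene and on its inability to reach C4. Any trans isomer is removed at this stage, because after step 8 it would be the 2R ketone.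

Step 8
Reactants: 12 (2S,4S)-5,7-bis(TBSO)-2-[3,4-bis(TBSO)phenyl]-8-[(E)-4-(TBDPSO)-3-methylbut-2-enyl]-4-methoxychromane
Product: 14 (2S)-5,7-bis(TBSO)-2-[3,4-bis(TBSO)phenyl]-8-[(E)-4-(TBDPSO)-3-methylbut-2-enyl]chroman-4-one, via C4 hemiketal 13 (not isolated)
Conditions: DDQ, CH2Cl2/pH 7 phosphate buffer (10:1), 0 °C
Reagents that add atoms: water, O
Why: DDQ abstracts hydride from C4–H (α to the methoxy oxygen, benzylic to the trioxygenated ring A, pseudo-axial in the cis isomer). Water adds to the oxocarbenium ion and hemiketal 13 loses methanol, the same oxidative cleavage of an electron-rich benzylic ether that removes dimethoxybenzyl groups. C2 is not involved and stays S.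

Step 9
Reactants: 14 (2S)-5,7-bis(TBSO)-2-[3,4-bis(TBSO)phenyl]-8-[(E)-4-(TBDPSO)-3-methylbut-2-enyl]chroman-4-one
Product: 15 licoleafol
Conditions: TBAF, AcOH (1:1, excess), THF, 0 °C to rt
Reagents that add atoms: none
Why: Fluoride cleaves the four aryl TBS ethers and the primary TBDPS ether. Acetic acid protonates each phenoxide as it forms, so ring C should not open by retro-oxa-Michael reaction and C2 should keep its configuration.

## Compound list

1 | 2-methyl-2-vinyloxirane (racemic) | C=CC1(C)CO1 | starting material
2 | (E)-4-chloro-2-methylbut-2-en-1-ol | C/C(=C\CCl)CO | intermediate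
3 | tert-butyl{[(E)-4-chloro-2-methylbut-2-en-1-yl]oxy}diphenylsilane | C/C(=C\CCl)CO[Si](c1ccccc1)(c1ccccc1)C(C)(C)C | intermediate
4 | 2,4,6-trihydroxybenzaldehyde | O=Cc1c(O)cc(O)cc1O | starting material
5 | 3-[(E)-4-(tert-butyldiphenylsilyloxy)-3-methylbut-2-enyl]-2,4,6-trihydroxybenzaldehyde | C/C(=C\Cc1c(O)cc(O)c(C=O)c1O)CO[Si](c1ccccc1)(c1ccccc1)C(C)(C)C | intermediate
6 | 4,6-bis(tert-butyldimethylsilyloxy)-3-[(E)-4-(tert-butyldiphenylsilyloxy)-3-methylbut-2-enyl]-2-hydroxybenzaldehyde | C/C(=C\Cc1c(O)c(C=O)c(O[Si](C)(C)C(C)(C)C)cc1O[Si](C)(C)C(C)(C)C)CO[Si](c1ccccc1)(c1ccccc1)C(C)(C)C | intermediate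
7 | 3,4-dihydroxybenzaldehyde | O=Cc1ccc(O)c(O)c1 | starting material
8 | 3,4-bis(tert-butyldimethylsilyloxy)benzaldehyde | O=Cc1ccc(O[Si](C)(C)C(C)(C)C)c(O[Si](C)(C)C(C)(C)C)c1 | intermediate
9 | 3,4-bis(tert-butyldimethylsilyloxy)styrene | C=Cc1ccc(O[Si](C)(C)C(C)(C)C)c(O[Si](C)(C)C(C)(C)C)c1 | intermediate
10 | 3,5-bis(tert-butyldimethylsilyloxy)-2-(dimethoxymethyl)-6-[(E)-4-(tert-butyldiphenylsilyloxy)-3-methylbut-2-enyl]phenol (dimethyl acetal of 6, not isolated) | C/C(=C\Cc1c(O)c(C(OC)OC)c(O[Si](C)(C)C(C)(C)C)cc1O[Si](C)(C)C(C)(C)C)CO[Si](c1ccccc1)(c1ccccc1)C(C)(C)C | intermediate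
11 | (6E)-3,5-bis(tert-butyldimethylsilyloxy)-6-(methoxymethylene)-2-[(E)-4-(tert-butyldiphenylsilyloxy)-3-methylbut-2-enyl]cyclohexa-2,4-dien-1-one (4-methoxy ortho-quinone methide, drawn as the E-methide, not isolated) | CO/C=C1\C(O[Si](C)(C)C(C)(C)C)=CC(O[Si](C)(C)C(C)(C)C)=C(C/C=C(\C)CO[Si](c2ccccc2)(c2ccccc2)C(C)(C)C)C1=O | intermediate
12 | (2S,4S)-5,7-bis(tert-butyldimethylsilyloxy)-2-[3,4-bis(tert-butyldimethylsilyloxy)phenyl]-8-[(E)-4-(tert-butyldiphenylsilyloxy)-3-methylbut-2-enyl]-4-methoxychromane (2,4-cis) | C/C(=C\Cc1c(O[Si](C)(C)C(C)(C)C)cc(O[Si](C)(C)C(C)(C)C)c2c1O[C@H](c1ccc(O[Si](C)(C)C(C)(C)C)c(O[Si](C)(C)C(C)(C)C)c1)C[C@@H]2OC)CO[Si](c1ccccc1)(c1ccccc1)C(C)(C)C | intermediate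
13 | (2S)-5,7-bis(tert-butyldimethylsilyloxy)-2-[3,4-bis(tert-butyldimethylsilyloxy)phenyl]-8-[(E)-4-(tert-butyldiphenylsilyloxy)-3-methylbut-2-enyl]-4-methoxychroman-4-ol (hemiketal, either configuration at C4, not isolated) | C/C(=C\Cc1c(O[Si](C)(C)C(C)(C)C)cc(O[Si](C)(C)C(C)(C)C)c2c1O[C@H](c1ccc(O[Si](C)(C)C(C)(C)C)c(O[Si](C)(C)C(C)(C)C)c1)CC2(O)OC)CO[Si](c1ccccc1)(c1ccccc1)C(C)(C)C | intermediate
14 | (2S)-5,7-bis(tert-butyldimethylsilyloxy)-2-[3,4-bis(tert-butyldimethylsilyloxy)phenyl]-8-[(E)-4-(tert-butyldiphenylsilyloxy)-3-methylbut-2-enyl]chroman-4-one | C/C(=C\Cc1c(O[Si](C)(C)C(C)(C)C)cc(O[Si](C)(C)C(C)(C)C)c2c1O[C@H](c1ccc(O[Si](C)(C)C(C)(C)C)c(O[Si](C)(C)C(C)(C)C)c1)CC2=O)CO[Si](c1ccccc1)(c1ccccc1)C(C)(C)C | intermediate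
15 | licoleafol, (2S)-2-(3,4-dihydroxyphenyl)-5,7-dihydroxy-8-[(E)-4-hydroxy-3-methylbut-2-enyl]chroman-4-one | C/C(=C\Cc1c(O)cc(O)c2c1O[C@H](c1ccc(O)c(O)c1)CC2=O)CO | target

## Step count and risks

Total: 9 steps. Longest linear sequence: 7 steps (1, 2, 3, 4, 7, 8, 9).

**Step 7 (key step, new method).** The most likely failure is low enantioselectivity, because a loosely ion-paired or adventitious-acid pathway can compete on so stabilised a cation. Acid-induced oligomerisation of the electron-rich styrene and erosion of the cis preference by reversible ionisation at C2 are further concerns.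

Fallback, from 6 and 9 and returning at 14: the coupling is run with trimethyl orthoformate and catalytic triflic acid in CH2Cl2 at low temperature, which is the known achiral three-component reaction. It should give the cis flavan as the racemate, that is 12 together with its mirror image, the (2R,4R)-4-methoxyflavan F1. The racemate is oxidised with DDQ as in step 8, F1 passing through the mirror-image hemiketal F2 to the (2R)-flavanone F3. Kinetic resolution by asymmetric transfer hydrogenation follows, with RuCl(p-cymene)(TsDPEN) and HCO2H/Et3N, in the antipode that reduces the 2R ketone faster. It should convert F3 into the cis-(2R,4R)-flavan-4-ol F4 and leave 14, which is separated by chromatography. Half of the material is given up.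

**Step 3.** The formyl group lowers the nucleophilicity of the ring carbons, so O-alkylation and double alkylation may overtake mono-C-alkylation.

Fallback, from 3 and returning at 5: the order of the two C–C bond formations is reversed. Phloroglucinol F5, used in large excess and more nucleophilic at carbon, is alkylated with 3 (DBU, NaI, THF) to 2-[(E)-4-(TBDPSO)-3-methylbut-2-enyl]benzene-1,3,5-triol F6. Vilsmeier–Haack formylation (POCl3, DMF; aqueous NaOAc) at either of the two equivalent free ring positions then gives 5.

**Step 4.** The risk is poor site selectivity between the two hydroxyls ortho to the formyl group. Silylation of the 2-hydroxyl would leave the wrong oxygen free and would later place the chain on C6.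

Fallback, from 3 and returning at 6: triol F6, made as in the fallback to step 3, is treated with two equivalents of TBSCl and imidazole. The unhindered hydroxyl and one of the two equivalent hydroxyls beside the chain react, giving 3,5-bis(TBSO)-2-[(E)-4-(TBDPSO)-3-methylbut-2-enyl]phenol F7, for which no regiochemical alternative exists beyond under- or over-silylation. Magnesium-mediated ortho-formylation (MgCl2, Et3N, paraformaldehyde, THF, reflux; Casnati–Skattebøl reaction) places the formyl group at the only free position ortho to the free hydroxyl and gives 6.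

**Step 8.** Hydride abstraction may occur at the wrong site: at C2–H, which is benzylic to the silylated catechol ring and would cost the stereocentre, or at the benzylic and allylic C1″ methylene. Further dehydrogenation of the product towards the flavone is also possible.

Fallback, from 12 and returning at 14: oxidation by hydride abstraction is replaced by substitution followed by alcohol oxidation. Mild acid in wet solvent (pyridinium p-toluenesulfonate, THF/H2O, 40 °C) exchanges the methoxy group for hydroxyl through the ring-A-stabilised C4 cation. This gives the (2S)-flavan-4-ol F8 as either C4 epimer, and Dess–Martin periodinane with NaHCO3 in CH2Cl2 oxidises it to 14.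

## Further compounds

F1 | step 7 | (2R,4R)-5,7-bis(tert-butyldimethylsilyloxy)-2-[3,4-bis(tert-butyldimethylsilyloxy)phenyl]-8-[(E)-4-(tert-butyldiphenylsilyloxy)-3-methylbut-2-enyl]-4-methoxychromane (mirror image of 12) | C/C(=C\Cc1c(O[Si](C)(C)C(C)(C)C)cc(O[Si](C)(C)C(C)(C)C)c2c1O[C@@H](c1ccc(O[Si](C)(C)C(C)(C)C)c(O[Si](C)(C)C(C)(C)C)c1)C[C@H]2OC)CO[Si](c1ccccc1)(c1ccccc1)C(C)(C)C
F2 | step 7 | (2R)-4-hydroxy-4-methoxy hemiketal, mirror-image series of 13 (either configuration at C4, not isolated) | C/C(=C\Cc1c(O[Si](C)(C)C(C)(C)C)cc(O[Si](C)(C)C(C)(C)C)c2c1O[C@@H](c1ccc(O[Si](C)(C)C(C)(C)C)c(O[Si](C)(C)C(C)(C)C)c1)CC2(O)OC)CO[Si](c1ccccc1)(c1ccccc1)C(C)(C)C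
F3 | step 7 | (2R)-5,7-bis(tert-butyldimethylsilyloxy)-2-[3,4-bis(tert-butyldimethylsilyloxy)phenyl]-8-[(E)-4-(tert-butyldiphenylsilyloxy)-3-methylbut-2-enyl]chroman-4-one (mirror image of 14) | C/C(=C\Cc1c(O[Si](C)(C)C(C)(C)C)cc(O[Si](C)(C)C(C)(C)C)c2c1O[C@@H](c1ccc(O[Si](C)(C)C(C)(C)C)c(O[Si](C)(C)C(C)(C)C)c1)CC2=O)CO[Si](c1ccccc1)(c1ccccc1)C(C)(C)C
F4 | step 7 | (2R,4R)-5,7-bis(tert-butyldimethylsilyloxy)-2-[3,4-bis(tert-butyldimethylsilyloxy)phenyl]-8-[(E)-4-(tert-butyldiphenylsilyloxy)-3-methylbut-2-enyl]chroman-4-ol (2,4-cis) | C/C(=C\Cc1c(O[Si](C)(C)C(C)(C)C)cc(O[Si](C)(C)C(C)(C)C)c2c1O[C@@H](c1ccc(O[Si](C)(C)C(C)(C)C)c(O[Si](C)(C)C(C)(C)C)c1)C[C@H]2O)CO[Si](c1ccccc1)(c1ccccc1)C(C)(C)C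
F5 | step 3 | phloroglucinol (benzene-1,3,5-triol) | Oc1cc(O)cc(O)c1
F6 | step 3 | 2-[(E)-4-(tert-butyldiphenylsilyloxy)-3-methylbut-2-enyl]benzene-1,3,5-triol | C/C(=C\Cc1c(O)cc(O)cc1O)CO[Si](c1ccccc1)(c1ccccc1)C(C)(C)C
F7 | step 4 | 3,5-bis(tert-butyldimethylsilyloxy)-2-[(E)-4-(tert-butyldiphenylsilyloxy)-3-methylbut-2-enyl]phenol | C/C(=C\Cc1c(O)cc(O[Si](C)(C)C(C)(C)C)cc1O[Si](C)(C)C(C)(C)C)CO[Si](c1ccccc1)(c1ccccc1)C(C)(C)C
F8 | step 8 | (2S)-5,7-bis(tert-butyldimethylsilyloxy)-2-[3,4-bis(tert-butyldimethylsilyloxy)phenyl]-8-[(E)-4-(tert-butyldiphenylsilyloxy)-3-methylbut-2-enyl]chroman-4-ol (either configuration at C4) | C/C(=C\Cc1c(O[Si](C)(C)C(C)(C)C)cc(O[Si](C)(C)C(C)(C)C)c2c1O[C@H](c1ccc(O[Si](C)(C)C(C)(C)C)c(O[Si](C)(C)C(C)(C)C)c1)CC2O)CO[Si](c1ccccc1)(c1ccccc1)C(C)(C)C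
A1 | alternative 1 | 3-ethoxycyclobut-2-en-1-one | CCOC1=CC(=O)C1
A2 | alternative 1 | triisopropyl{[(E)-6-(tert-butyldimethylsilyloxy)-5-methylhex-4-en-1-yn-1-yl]oxy}silane | C/C(=C\CC#CO[Si](C(C)C)(C(C)C)C(C)C)CO[Si](C)(C)C(C)(C)C
A3 | alternative 1 | 2-[(E)-4-(tert-butyldimethylsilyloxy)-3-methylbut-2-enyl]-5-ethoxy-3-(triisopropylsilyloxy)phenol | C/C(=C\Cc1c(O)cc(OCC)cc1O[Si](C(C)C)(C(C)C)C(C)C)CO[Si](C)(C)C(C)(C)C
A4 | alternative 2 | 2-[3,4-bis(tert-butyldimethylsilyloxy)phenyl]-5,7-bis(tert-butyldimethylsilyloxy)-8-[(E)-4-(tert-butyldimethylsilyloxy)-3-methylbut-2-enyl]-4-methylene-4H-1,3-benzodioxine (racemic at C2) | C=C1OC(c2ccc(O[Si](C)(C)C(C)(C)C)c(O[Si](C)(C)C(C)(C)C)c2)Oc2c(C/C=C(\C)CO[Si](C)(C)C(C)(C)C)c(O[Si](C)(C)C(C)(C)C)cc(O[Si](C)(C)C(C)(C)C)c21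
A5 | alternative 2 | (2S)-pentakis-O-TBS licoleafol | C/C(=C\Cc1c(O[Si](C)(C)C(C)(C)C)cc(O[Si](C)(C)C(C)(C)C)c2c1O[C@H](c1ccc(O[Si](C)(C)C(C)(C)C)c(O[Si](C)(C)C(C)(C)C)c1)CC2=O)CO[Si](C)(C)C(C)(C)C
A6 | alternative 3 | 2-[(E)-4-(tert-butyldiphenylsilyloxy)-3-methylbut-2-enyl]-3,5-bis(methoxymethoxy)-6-(trimethylsilyl)phenyl trifluoromethanesulfonate | C/C(=C\Cc1c(OCOC)cc(OCOC)c([Si](C)(C)C)c1OS(=O)(=O)C(F)(F)F)CO[Si](c1ccccc1)(c1ccccc1)C(C)(C)C
A7 | alternative 3 | methyl (S)-3-[3,4-bis(methoxymethoxy)phenyl]-3-hydroxypropanoate | COC(=O)C[C@H](O)c1ccc(OCOC)c(OCOC)c1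
A8 | alternative 3 | (2S)-tetrakis-O-methoxymethyl, O-TBDPS licoleafol | C/C(=C\Cc1c(OCOC)cc(OCOC)c2c1O[C@H](c1ccc(OCOC)c(OCOC)c1)CC2=O)CO[Si](c1ccccc1)(c1ccccc1)C(C)(C)C
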